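Everything rests on one disconnection: ring B is opened at C8–C9 and the side chain at C11–C12, because C8 (a ketone before it becomes the exocyclic methylene) and the C13 ketone stand 1,5 across C9–C11–C12. An intramolecular de Mayo reaction makes both bonds at once: the enol of a 1,3-diketone adds to a vinyl group (C9=C11) on quaternary C10, closing ring B, and retro-aldol opening of the cyclobutanol releases the C9 side chain with its C13 carbonyl. The precursor 18 is a ring A cyclohexane with C4, C5 and C10 already set, a 2,4-dioxo chain on C5 and the vinyl group on C10.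

Key step: step 14

Remark: labdane numbering is used throughout, and the TADDOL antipode in step 3 is assumed, on the model known for α-substituted acroleins, to be the one that gives 6 in the configuration drawn.

Step 1
Reactants: 1 2-(2-bromoethyl)-2-methyl-1,3-dioxolane
Product: 2 3-(2-methyl-1,3-dioxolan-2-yl)propanal
Conditions: Mg, THF, 25 °C; then DMF, 0 °C; H2O
Reagents that add atoms: N,N-dimethylformamide, CN(C)C=O
Why: Formylation of the ketal-bearing Grignard reagent by DMF (Bouveault aldehyde synthesis) is a standard one-carbon extension that leaves the dioxolane intact.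

Step 2
Reactants: 2 3-(2-methyl-1,3-dioxolan-2-yl)propanal; 3 2-(triphenylphosphanylidene)propanal
Product: 4 (2E)-2-methyl-5-(2-methyl-1,3-dioxolan-2-yl)pent-2-enal
Conditions: toluene, 80 °C
Reagents that add atoms: none
Why: Wittig reaction of the stabilised α-methyl formyl ylide with an aliphatic aldehyde should give the (E)-trisubstituted enal, the alkene geometry that later becomes the C5/C10 relationship.

Step 3
Reactants: 4 (2E)-2-methyl-5-(2-methyl-1,3-dioxolan-2-yl)pent-2-enal; 5 (1E)-3-(tert-butyldimethylsilyloxy)-N,N-dimethylbuta-1,3-dien-1-amine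
Product: 6 amino siloxy cyclohexene carbaldehyde (cycloadduct)
Conditions: 1-naphthyl-TADDOL (20 mol %), toluene, −78 → −40 °C
Reagents that add atoms: none
Why: Hydrogen-bond-catalysed asymmetric Diels–Alder reaction of an α-substituted enal with an amino siloxy diene: the amino terminus bonds to the formyl-bearing carbon (quaternary C10), suprafacial addition to the (E)-alkene puts the C5 side chain cis to the C10 methyl and trans to the formyl group, and the chiral diol shields one enal face and so fixes the absolute configuration of both centres.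

Step 4
Reactants: 6 amino siloxy cyclohexene carbaldehyde
Product: 8 (4S,5R)-4-ethenyl-4-methyl-5-[2-(2-methyl-1,3-dioxolan-2-yl)ethyl]cyclohex-2-en-1-one, via vinyl silyl enol ether 7 (not isolated)
Conditions: Ph3PCH3Br, KOtBu, THF, 0 °C; then 48% aq. HF, MeCN, 0 °C
Reagents that add atoms: methyltriphenylphosphonium bromide, C[P+](c1ccccc1)(c1ccccc1)c1ccccc1.[Br-]
Why: Wittig methylenation of the non-enolisable aldehyde while the ketone is masked as its silyl enol ether, then acid hydrolysis and E1cB loss of dimethylamine, should give the 4-vinyl enone without touching C5 or C10.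

Step 5
Reactants: 8 (4S,5R)-4-ethenyl-4-methyl-5-[2-(2-methyl-1,3-dioxolan-2-yl)ethyl]cyclohex-2-en-1-one
Product: 9 6-(hydroxymethyl) enone
Conditions: LiN(iPr)2, THF, −78 °C; CH2O (gas)
Reagents that add atoms: formaldehyde, C=O
Why: Kinetic deprotonation can only occur at the α' carbon C4 because the γ carbon C10 is quaternary, and aldol addition of the dienolate to formaldehyde installs C19 (the C4 configuration formed here is erased in step 7).

Step 6
Reactants: 9 6-(hydroxymethyl) enone
Product: 10 6-(tert-butyldiphenylsilyloxymethyl) enone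
Conditions: tBuPh2SiCl, imidazole, DMF, 0 °C → rt
Reagents that add atoms: tert-butyl(chloro)diphenylsilane, CC(C)(C)[Si](Cl)(c1ccccc1)c1ccccc1
Why: Standard silylation of the primary alcohol gives a β-silyloxy ketone that can no longer undergo retro-aldol cleavage and carries a group stable to every later step.

Step 7
Reactants: 10 6-(tert-butyldiphenylsilyloxymethyl) enone
Product: 11 6-methyl-6-(silyloxymethyl) enone
Conditions: LiN(iPr)2, THF/DMPU, −78 °C; MeI, −78 → −40 °C
Reagents that add atoms: iodomethane, CI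
Why: Alkylation of the cross-conjugated dienolate, as in the α'-alkylation of 5-substituted cyclohex-2-enones, should occur on the face anti to the adjacent C5 side chain, so the new methyl is trans and the silyloxymethyl group cis to that chain (quaternary C4).

Step 8
Reactants: 11 6-methyl-6-(silyloxymethyl) enone
Product: 12 saturated C3 ketone
Conditions: [(Ph3P)CuH]6 (0.4 equiv), H2O (2 equiv), benzene, rt
Reagents that add atoms: none
Why: Conjugate reduction by [(Ph3P)CuH]6 is selective for the enone C=C bond and leaves the isolated vinyl group, the ketal and the silyl ether alone.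

Step 9
Reactants: 12 saturated C3 ketone
Product: 13 tosylhydrazone
Conditions: TsNHNH2, PPTS (cat.), 4 Å MS, THF, 60 °C
Reagents that add atoms: 4-methylbenzenesulfonohydrazide, Cc1ccc(S(=O)(=O)NN)cc1
Why: Condensation of the ketone with the sulfonyl hydrazide gives the hydrazone needed for a non-radical and non-basic deoxygenation; the carbonyl is neopentyl but open on its C2 side.

Step 10
Reactants: 13 tosylhydrazone
Product: 14 ring A ketal
Conditions: catecholborane, CHCl3, 0 °C; then NaOAc·3H2O, 60 °C
Reagents that add atoms: none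
Why: Caglioti-type reduction, by hydride addition to the C=N bond and acetate-induced loss of sulfinate and N2 from the diazene, turns C3 into CH2 at a temperature at which catecholborane does not hydroborate the vinyl group.

Step 11
Reactants: 14 ring A ketal
Product: 15 ring A methyl ketone
Conditions: PPTS, acetone/H2O, 60 °C
Reagents that add atoms: water, O
Why: Mild acid-catalysed ketal hydrolysis frees the C8 methyl ketone while the hindered silyl ether stays.

Step 12
Reactants: 15 ring A methyl ketone; 16 (tert-butyldimethylsilyloxy)acetaldehyde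
Product: 17 β-hydroxy ketone
Conditions: (c-C6H11)2BCl, Et3N, Et2O, −78 → 0 °C; then 16, −78 °C; H2O2, pH 7 buffer, MeOH
Reagents that add atoms: none
Why: Boron-mediated aldol addition: the dialkylboron chloride with triethylamine enolises a methyl ketone on the methyl side (C12), and the enolate adds to the aldehyde to form C12–C13, the carbinol configuration being irrelevant.

Step 13
Reactants: 17 β-hydroxy ketone
Product: 18 ring A vinyl 1,3-diketone
Conditions: Dess–Martin periodinane, NaHCO3, CH2Cl2, rt
Reagents that add atoms: none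
Why: Dess–Martin oxidation of the β-hydroxy ketone gives the 1,3-diketone under buffered conditions that spare both silyl ethers.

Step 14
Reactants: 18 ring A vinyl 1,3-diketone
Product: 20 trans-decalin 8,13-diketone, via cyclobutanol 19 (not isolated)
Conditions: hν (medium-pressure Hg lamp, Pyrex filter), degassed MeCN (0.005 M), rt; then Et3N, CH2Cl2, rt
Reagents that add atoms: none
Why: The hydrogen-bonded enol of the diketone (C8(OH)=C12–C13=O) is the chromophore: its excited state adds stepwise, through a 1,4-biradical, to the tethered C9=C11 double bond ([2+2] photocycloaddition), and the β-hydroxy ketone cyclobutane 19 then undergoes retro-aldol cleavage of the temporary C8–C12 bond; this is the de Mayo reaction in its intramolecular form, a known reaction type. Ring B closes in the six-membered exo mode by C8–C9 bonding across the four-atom tether C7–C6–C5–C10, and C11–C12 bonding completes the cyclobutane. The ring fusion is not formed here: the trans relationship of the C5 chain and the C10 vinyl group, set in step 3, becomes the trans-decalin. The only new stereocentre, C9, is α to the C8 ketone and is placed under thermodynamic control by triethylamine, which should leave the side chain equatorial and cis to the C10 methyl. The step needs straight and not crossed regiochemistry, which the short tether secures (the crossed adduct would need a bridged seven-membered ring), and it needs cycloaddition to outrun hydrogen abstraction and intermolecular addition, for which the silyl ethers offer no weak γ C–H bond, filtered light leaves the saturated carbonyls unexcited and the solution is dilute.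

Step 15
Reactants: 20 trans-decalin 8,13-diketone
Product: 21 16-hydroxy 8,13-diketone
Conditions: HF·pyridine, pyridine, THF, 0 °C
Reagents that add atoms: none
Why: Buffered HF cleaves the unhindered primary silyl ether next to the C13 ketone much faster than the neopentyl diphenylsilyl ether (selective desilylation).

Step 16
Reactants: 21 16-hydroxy 8,13-diketone
Product: 23 butenolide 8-ketone, via phosphoranylidene acetate 22 (not isolated)
Conditions: Ph3P=C=C=O, toluene, 90 °C
Reagents that add atoms: (triphenylphosphanylidene)ketene, O=C=C=P(c1ccccc1)(c1ccccc1)c1ccccc1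
Why: The alcohol adds to the ketene ylide to give an ester ylide that closes onto the adjacent C13 ketone by intramolecular Wittig reaction, so the new C13=C14 bond is held Z inside the butenolide, while the hindered C8 ketone is out of reach.

Step 17
Reactants: 23 butenolide 8-ketone
Product: 24 8(17)-methylidene butenolide
Conditions: Zn, CH2Br2, TiCl4, THF/CH2Cl2, 0 °C → rt
Reagents that add atoms: dibromomethane, BrCBr
Why: Takai–Lombardo methylenation is non-basic and ketone-selective, so it should convert the hindered C8 ketone to the exocyclic alkene without epimerising C9 or attacking the lactone.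

Step 18
Reactants: 24 8(17)-methylidene butenolide
Product: 27 triisopropylsilyl (Z)-acetoxy enoate, via lithium carboxylate 25 (not isolated), via hydroxy silyl ester 26 (not isolated)
Conditions: LiOH·H2O (1.05 equiv), THF/H2O, 0 °C; evaporate; iPr3SiCl, DMF, 0 °C; then Ac2O, DMAP, pyridine, 0 °C
Reagents that add atoms: lithium hydroxide, [Li+].[OH-]; chlorotriisopropylsilane, CC(C)[Si](Cl)(C(C)C)C(C)C; acetic anhydride, CC(=O)OC(C)=O
Why: Saponification of the butenolide gives the (Z)-hydroxy carboxylate, which is silylated at the carboxylate (no acyl activation) and acetylated at the primary alcohol before it can relactonise, the alkene geometry being inherited from the ring and C19 staying protected.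

Step 19
Reactants: 27 triisopropylsilyl (Z)-acetoxy enoate
Product: 28 (2Z)-3-(acetoxymethyl)-5-[(1R,4aS,5R,8aS)-5-(hydroxymethyl)-5,8a-dimethyl-2-methylidenedecahydronaphthalen-1-yl]pent-2-enoic acid
Conditions: HF·pyridine, THF, 0 °C → rt
Reagents that add atoms: none
Why: Fluoride-mediated desilylation removes the labile silyl ester and the C19 silyl ether in one operation without touching the allylic acetate, the acid or the exocyclic alkene.

Compound list
1 | 2-(2-bromoethyl)-2-methyl-1,3-dioxolane | CC1(CCBr)OCCO1 | starting material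
2 | 3-(2-methyl-1,3-dioxolan-2-yl)propanal | CC1(CCC=O)OCCO1 | intermediate
3 | 2-(triphenylphosphanylidene)propanal | CC(C=O)=P(c1ccccc1)(c1ccccc1)c1ccccc1 | starting material
4 | (2E)-2-methyl-5-(2-methyl-1,3-dioxolan-2-yl)pent-2-enal | CC1(CC/C=C(\C)C=O)OCCO1 | intermediate
5 | (1E)-3-(tert-butyldimethylsilyloxy)-N,N-dimethylbuta-1,3-dien-1-amine | CN(C)/C=C/C(=C)O[Si](C)(C)C(C)(C)C | starting material
6 | 4-(tert-butyldimethylsilyloxy)-2-(dimethylamino)-1-methyl-6-[2-(2-methyl-1,3-dioxolan-2-yl)ethyl]cyclohex-3-ene-1-carbaldehyde; C1 methyl cis and formyl trans to the C6 side chain, amino group cis to formyl | CC1(CC[C@@H]2CC(O[Si](C)(C)C(C)(C)C)=C[C@@H](N(C)C)[C@@]2(C)C=O)OCCO1 | intermediate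
7 | 1-ethenyl analogue of 6 (silyl enol ether, same configuration) | CC1(CC[C@@H]2CC(O[Si](C)(C)C(C)(C)C)=C[C@@H](N(C)C)[C@@]2(C)C=C)OCCO1 | intermediate (not isolated)
8 | (4S,5R)-4-ethenyl-4-methyl-5-[2-(2-methyl-1,3-dioxolan-2-yl)ethyl]cyclohex-2-en-1-one; vinyl trans and methyl cis to the side chain | CC1(CC[C@@H]2CC(=O)C=C[C@@]2(C)C=C)OCCO1 | intermediate
9 | 6-(hydroxymethyl) derivative of 8; hydroxymethyl trans to the C5 side chain | CC1(CC[C@@H]2[C@@H](CO)C(=O)C=C[C@@]2(C)C=C)OCCO1 | intermediate
10 | tert-butyldiphenylsilyl ether of 9 | CC1(CC[C@@H]2[C@@H](CO[Si](c3ccccc3)(c3ccccc3)C(C)(C)C)C(=O)C=C[C@@]2(C)C=C)OCCO1 | intermediate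
11 | 4-ethenyl-4,6-dimethyl-6-(tert-butyldiphenylsilyloxymethyl)-5-[2-(2-methyl-1,3-dioxolan-2-yl)ethyl]cyclohex-2-en-1-one; 6-methyl trans and silyloxymethyl cis to the side chain | CC1(CC[C@@H]2[C@](C)(CO[Si](c3ccccc3)(c3ccccc3)C(C)(C)C)C(=O)C=C[C@@]2(C)C=C)OCCO1 | intermediate
12 | 2,3-dihydro derivative of 11 (cyclohexanone, same configuration) | CC1(CC[C@@H]2[C@](C)(CO[Si](c3ccccc3)(c3ccccc3)C(C)(C)C)C(=O)CC[C@@]2(C)C=C)OCCO1 | intermediate
13 | 4-methylbenzenesulfonylhydrazone of 12 | CC1(CC[C@@H]2[C@](C)(CO[Si](c3ccccc3)(c3ccccc3)C(C)(C)C)C(=NNS(=O)(=O)c3ccc(C)cc3)CC[C@@]2(C)C=C)OCCO1 | intermediate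
14 | tert-butyl{[3-ethenyl-1,3-dimethyl-2-[2-(2-methyl-1,3-dioxolan-2-yl)ethyl]cyclohexyl]methoxy}diphenylsilane; C4, C5 and C10 as in the target | CC1(CC[C@@H]2[C@](C)(CO[Si](c3ccccc3)(c3ccccc3)C(C)(C)C)CCC[C@@]2(C)C=C)OCCO1 | intermediate
15 | 4-{2-[(tert-butyldiphenylsilyloxy)methyl]-6-ethenyl-2,6-dimethylcyclohexyl}butan-2-one; ring configuration as in 14 | CC(=O)CC[C@@H]1[C@](C)(CO[Si](c2ccccc2)(c2ccccc2)C(C)(C)C)CCC[C@@]1(C)C=C | intermediate
16 | (tert-butyldimethylsilyloxy)acetaldehyde | O=CCO[Si](C)(C)C(C)(C)C | starting material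
17 | 1-(tert-butyldimethylsilyloxy)-2-hydroxy-6-{2-[(tert-butyldiphenylsilyloxy)methyl]-6-ethenyl-2,6-dimethylcyclohexyl}hexan-4-one; both carbinol epimers | CC(C)(C)[Si](C)(C)OCC(O)CC(=O)CC[C@@H]1[C@](C)(CO[Si](c2ccccc2)(c2ccccc2)C(C)(C)C)CCC[C@@]1(C)C=C | intermediate
18 | 1-(tert-butyldimethylsilyloxy)-6-{2-[(tert-butyldiphenylsilyloxy)methyl]-6-ethenyl-2,6-dimethylcyclohexyl}hexane-2,4-dione; ring configuration as in 14 (key-step precursor) | CC(C)(C)[Si](C)(C)OCC(=O)CC(=O)CC[C@@H]1[C@](C)(CO[Si](c2ccccc2)(c2ccccc2)C(C)(C)C)CCC[C@@]1(C)C=C | intermediate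
19 | cyclobutanol photoadduct with C8–C9 and C11–C12 formed; configuration at C8, C9 and C12 not assigned | CC(C)(C)[Si](C)(C)OCC(=O)C1CC2C1(O)CC[C@@H]1[C@](C)(CO[Si](c3ccccc3)(c3ccccc3)C(C)(C)C)CCC[C@@]21C | intermediate (not isolated)
20 | 5-[(tert-butyldiphenylsilyloxy)methyl]-5,8a-dimethyl-1-[4-(tert-butyldimethylsilyloxy)-3-oxobutyl]octahydronaphthalen-2(1H)-one; trans-decalin, C4, C5, C9 and C10 as in the target (key-step product) | O=C1CC[C@@H]2[C@](C)(CO[Si](c3ccccc3)(c3ccccc3)C(C)(C)C)CCC[C@@]2(C)[C@@H]1CCC(=O)CO[Si](C)(C)C(C)(C)C | intermediate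
21 | 1-(4-hydroxy-3-oxobutyl) analogue of 20 | O=C1CC[C@@H]2[C@](C)(CO[Si](c3ccccc3)(c3ccccc3)C(C)(C)C)CCC[C@@]2(C)[C@@H]1CCC(=O)CO | intermediate
22 | (triphenylphosphanylidene)acetate ester of 21 | O=C1CC[C@@H]2[C@](C)(CO[Si](c3ccccc3)(c3ccccc3)C(C)(C)C)CCC[C@@]2(C)[C@@H]1CCC(=O)COC(=O)C=P(c1ccccc1)(c1ccccc1)c1ccccc1 | intermediate (not isolated)
23 | 4-{2-[5-(tert-butyldiphenylsilyloxymethyl)-5,8a-dimethyl-2-oxodecahydronaphthalen-1-yl]ethyl}furan-2(5H)-one | O=C1CC[C@@H]2[C@](C)(CO[Si](c3ccccc3)(c3ccccc3)C(C)(C)C)CCC[C@@]2(C)[C@@H]1CCC1=CC(=O)OC1 | intermediate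
24 | 2-methylidene analogue of 23 (C8=C17) | C=C1CC[C@@H]2[C@](C)(CO[Si](c3ccccc3)(c3ccccc3)C(C)(C)C)CCC[C@@]2(C)[C@@H]1CCC1=CC(=O)OC1 | intermediate
25 | lithium (2Z)-3-(hydroxymethyl)-5-[5-(tert-butyldiphenylsilyloxymethyl)-5,8a-dimethyl-2-methylidenedecahydronaphthalen-1-yl]pent-2-enoate | C=C1CC[C@@H]2[C@](C)(CO[Si](c3ccccc3)(c3ccccc3)C(C)(C)C)CCC[C@@]2(C)[C@@H]1CC/C(=C/C(=O)[O-])CO.[Li+] | intermediate (not isolated)
26 | triisopropylsilyl ester of the acid of 25 | C=C1CC[C@@H]2[C@](C)(CO[Si](c3ccccc3)(c3ccccc3)C(C)(C)C)CCC[C@@]2(C)[C@@H]1CC/C(=C/C(=O)O[Si](C(C)C)(C(C)C)C(C)C)CO | intermediate (not isolated)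
27 | triisopropylsilyl (2Z)-3-(acetoxymethyl)-5-[5-(tert-butyldiphenylsilyloxymethyl)-5,8a-dimethyl-2-methylidenedecahydronaphthalen-1-yl]pent-2-enoate | C=C1CC[C@@H]2[C@](C)(CO[Si](c3ccccc3)(c3ccccc3)C(C)(C)C)CCC[C@@]2(C)[C@@H]1CC/C(=C/C(=O)O[Si](C(C)C)(C(C)C)C(C)C)COC(C)=O | intermediate
28 | (2Z)-3-(acetoxymethyl)-5-[(1R,4aS,5R,8aS)-5-(hydroxymethyl)-5,8a-dimethyl-2-methylidenedecahydronaphthalen-1-yl]pent-2-enoic acid | C=C1CC[C@@H]2[C@](C)(CO)CCC[C@@]2(C)[C@@H]1CC/C(=C/C(=O)O)COC(C)=O | target

Total step count: 19. Longest linear sequence: 19 steps (1 → 28); 3, 5 and 16 are bought.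

The three steps most likely to fail:

Step 14 (key step). The excited enol may decay or fragment faster than the hindered vinyl group traps it, or the biradical may close in the crossed sense. The fallback is thermal and radical-based; it sets out from 15 and returns at 20. Kinetic silylation (LiN(iPr)2, Me3SiCl) gives the methyl-side trimethylsilyl enol ether F1, and Rubottom oxidation with m-chloroperbenzoic acid gives the hydroxymethyl ketone F2. Cleavage with H5IO6 gives the propanoic acid F3, which PhSeSePh and PBu3 convert to the Se-phenyl selenoester F4. In a tin-radical chain with tributyl{2-[(tert-butyldimethylsilyloxy)methyl]prop-2-en-1-yl}stannane and azobis(isobutyronitrile) in benzene at 80 °C, the acyl radical should close ring B in the 6-exo mode at C9 and the C11 radical should take up the allyl unit, giving the methylidene ketone F5. Ozonolysis (O3, then Me2S) of its 1,1-disubstituted alkene gives 20.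

Step 3. The α-branched, β-substituted enal may bind the chiral diol weakly, so that conversion is slow or the uncatalysed cycloaddition erodes the enantiomeric purity. The fallback replaces catalyst control by a stoichiometric auxiliary on the diene; it sets out from 4 and returns at 8. (3E)-4-Methoxybut-3-en-2-one and (2R,5R)-2,5-diphenylpyrrolidine give the vinylogous amide F6, and KN(SiMe3)2 with tert-butyldimethylsilyl chloride gives the chiral amino siloxy diene F7. Thermal cycloaddition with 4 in toluene (rt to 60 °C) gives the auxiliary-bearing cycloadduct F8, and methylenation as in step 4 gives the vinyl silyl enol ether F9. Aqueous HF then releases 8 and the recoverable pyrrolidine.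

Step 18. The (Z)-hydroxy silyl ester 26 may close back to the butenolide faster than its hydroxyl group is acetylated. The fallback forms the alkene by olefination of an acetoxy ketone instead of opening a lactone; it sets out from 21 and returns at 28. Acetylation (Ac2O, pyridine) gives the acetoxy ketone F10. A Horner–Wadsworth–Emmons reaction at the unhindered C13 ketone with 2-(trimethylsilyl)ethyl (diethoxyphosphoryl)acetate (LiCl, DBU, MeCN) gives both geometric isomers, from which the (Z)-silylethyl enoate F11 is separated by chromatography. Methylenation of C8 as in step 17 gives the methylidene silylethyl ester F12, and tetrabutylammonium fluoride buffered with acetic acid removes the silylethyl ester and the C19 silyl ether to give 28.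

Further compounds
F1 | step 14 | trimethylsilyl enol ether of 15 (methyl side) | C=C(O[Si](C)(C)C)CC[C@@H]1[C@](C)(CO[Si](c2ccccc2)(c2ccccc2)C(C)(C)C)CCC[C@@]1(C)C=C
F2 | step 14 | 1-hydroxy-4-{2-[(tert-butyldiphenylsilyloxy)methyl]-6-ethenyl-2,6-dimethylcyclohexyl}butan-2-one | OCC(=O)CC[C@@H]1[C@](C)(CO[Si](c2ccccc2)(c2ccccc2)C(C)(C)C)CCC[C@@]1(C)C=C
F3 | step 14 | 3-{2-[(tert-butyldiphenylsilyloxy)methyl]-6-ethenyl-2,6-dimethylcyclohexyl}propanoic acid | OC(=O)CC[C@@H]1[C@](C)(CO[Si](c2ccccc2)(c2ccccc2)C(C)(C)C)CCC[C@@]1(C)C=C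
F4 | step 14 | Se-phenyl selenoester of F3 | O=C([Se]c1ccccc1)CC[C@@H]1[C@](C)(CO[Si](c2ccccc2)(c2ccccc2)C(C)(C)C)CCC[C@@]1(C)C=C
F5 | step 14 | 5-[(tert-butyldiphenylsilyloxy)methyl]-5,8a-dimethyl-1-{3-[(tert-butyldimethylsilyloxy)methyl]but-3-en-1-yl}octahydronaphthalen-2(1H)-one | O=C1CC[C@@H]2[C@](C)(CO[Si](c3ccccc3)(c3ccccc3)C(C)(C)C)CCC[C@@]2(C)[C@@H]1CCC(=C)CO[Si](C)(C)C(C)(C)C
F6 | step 3 | (3E)-4-[(2R,5R)-2,5-diphenylpyrrolidin-1-yl]but-3-en-2-one | CC(=O)/C=C/N1[C@@H](c2ccccc2)CC[C@@H]1c1ccccc1
F7 | step 3 | (2R,5R)-1-[(1E)-3-(tert-butyldimethylsilyloxy)buta-1,3-dien-1-yl]-2,5-diphenylpyrrolidine | C=C(O[Si](C)(C)C(C)(C)C)/C=C/N1[C@@H](c2ccccc2)CC[C@@H]1c1ccccc1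
F8 | step 3 | analogue of 6 with (2R,5R)-2,5-diphenylpyrrolidin-1-yl in place of dimethylamino | CC1(CC[C@@H]2CC(O[Si](C)(C)C(C)(C)C)=C[C@@H](N3[C@@H](c4ccccc4)CC[C@@H]3c3ccccc3)[C@@]2(C)C=O)OCCO1
F9 | step 3 | analogue of 7 with (2R,5R)-2,5-diphenylpyrrolidin-1-yl in place of dimethylamino | CC1(CC[C@@H]2CC(O[Si](C)(C)C(C)(C)C)=C[C@@H](N3[C@@H](c4ccccc4)CC[C@@H]3c3ccccc3)[C@@]2(C)C=C)OCCO1
F10 | step 18 | acetate of 21 | O=C1CC[C@@H]2[C@](C)(CO[Si](c3ccccc3)(c3ccccc3)C(C)(C)C)CCC[C@@]2(C)[C@@H]1CCC(=O)COC(C)=O
F11 | step 18 | 2-(trimethylsilyl)ethyl (2Z)-3-(acetoxymethyl)-5-[5-(tert-butyldiphenylsilyloxymethyl)-5,8a-dimethyl-2-oxodecahydronaphthalen-1-yl]pent-2-enoate | O=C1CC[C@@H]2[C@](C)(CO[Si](c3ccccc3)(c3ccccc3)C(C)(C)C)CCC[C@@]2(C)[C@@H]1CC/C(=C/C(=O)OCC[Si](C)(C)C)COC(C)=O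
F12 | step 18 | 2-methylidene analogue of F11 | C=C1CC[C@@H]2[C@](C)(CO[Si](c3ccccc3)(c3ccccc3)C(C)(C)C)CCC[C@@]2(C)[C@@H]1CC/C(=C/C(=O)OCC[Si](C)(C)C)COC(C)=O
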